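## The problem

The target is a tridepside: three orsellinate-type benzene rings joined head to tail by two aryl ester bonds. The C4 oxygen of ring A carries the C1 carbonyl of ring B, and the C4 oxygen of ring B carries the C1 carbonyl of ring C. There is no stereocentre, so the difficulty lies in regiochemistry and in telling apart six acidic groups: the ring A carboxylic acid, the hydrogen-bonded C2 hydroxyls of rings A, B and C, and the C4 and C5 hydroxyls of ring C. Each ester carbonyl sits between an ortho methyl and an ortho hydroxyl, so both depside bonds are hindered to make. Once made, they are aryl esters that hydroxide, alkoxide, free phenoxide and strong Lewis acids cleave or scramble. Ring A is a free β-resorcylic acid that decarboxylates easily, and ring C is a 1,2,4-trioxygenated arene that oxidises in air, so both must be unmasked last and under neutral conditions. When the second ester is formed, the ring B C4 hydroxyl must be the only reactive hydroxyl in the molecule. The feature that opens the chosen route is the pattern of ring B: C1 ester carbonyl, C2 hydroxyl, C4 oxygen, C6 methyl, hydrogen at C3 and C5. This is what results when a vinylketene (C5, C6, C1 and, as the ketene carbon, C2) combines with a terminal ynol ether (C3 and C4).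

## Retrosynthesis

**Final unmasking.** The last bonds cut are the five benzylic C–O bonds of 26 (benzyl ester and C2 benzyl ether on ring A, three benzyl ethers on ring C), giving 27. Hydrogenolysis is the only deprotection neutral enough for two aryl esters, a free salicylic acid and an oxidisable ring C; Lewis-acid ether cleavage or saponification would attack the depside bonds first. The forward step asks only that nothing else be reduced.

**Ring B–ring C ester.** Cutting the ester C–O bond between the ring B C4 oxygen and the ring C carbonyl divides 26 into the didepside phenol 20 and the acid 24. This bond is cut before the A–B ester because ring C is the oxidisable part and is best brought in last. In 20 the C4 hydroxyl is the only one not locked in a hydrogen bond. The forward reaction must acylate a phenol with a 2,6-disubstituted benzoic acid, for which activation as the mixed anhydride 25 is the established answer.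

**Ring C.** The acid 24 goes back through its benzyl ester 23 to the triol 22, and the C5–O bond of 22 is cut to give benzyl orsellinate 2. C5 is the only free position para to a phenolic oxygen (the C2 oxygen; para to the C4 oxygen lies C1), and that is where a persulfate oxidation attacks. Electrophilic halogenation or formylation of 2 would have to choose between C3 and C5. Precursor 2 is one step from orsellinic acid 1 and is shared with ring A.

**Ring B (key disconnection).** 20 comes from its silyl ether 19. In 19 three ring B bonds are cut: C2–C3 and C4–C5 return the two carbons of the siloxyalkyne 16, and C1–C2 opens the ring to the vinylketene 17 and so to the diazo ketone 12. Against the obvious neighbour, esterifying 5 with a protected orsellinic acid, this cut makes the hindered A–B ester before ring B exists, while its carbonyl is still an unhindered enoate. It also delivers the two ring B oxygens already differentiated, as a hydrogen-bonded C2 hydroxyl and a C4 silyl ether. The forward reaction must give one regiochemistry in the ketene–alkyne cycloaddition and must keep the ketene from every nucleophile but the alkyne. For that reason the enoate is taken in the E form, where the ester carbonyl cannot reach the ketene carbon. A Z enoate would allow six-electron closure through the ester oxygen, and its carboxylic acid precursor, an aryl hydrogen maleate, would tend to revert to cyclic anhydride and phenol.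

**Diazo ketone.** The diazo carbon of 12 is traced back to the acetyl methyl group of 10 by way of the trifluoroacetyl diketone 11. Diazo transfer to an activated methyl ketone is preferred over acylating a diazoalkane with an acid chloride, because the fumarate-like double bond is a strong dipolarophile. The forward step asks for kinetic enolisation of a methyl ketone in a molecule that also holds an aryl ester and a Michael acceptor; this is the delicate point of the approach.

**Enoate ester.** The ester C–O bond of 10 is cut to the phenol 5 and the keto acid 9. The C2=C3 bond of 9 (through its tert-butyl ester 8) is cut to butane-2,3-dione 6 and the stabilised ylide 7. A Wittig reaction fixes both the position of the methyl group and the E geometry, which opening an unsymmetrical cyclic anhydride with a phenol would leave to chance.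

**Ring A.** The phenol 5 goes back through the allyl ether 4 and the mono-allyl ether 3 to 2 and 1. The order of the two alkylations rests on the difference between the free C4 hydroxyl and the hydrogen-bonded C2 hydroxyl. The allyl group is chosen because its removal spares benzyl groups.

**Siloxyalkyne.** The O–Si bond of 16 is cut to lithium ethynolate 15, and the C–O bond of 15 to lithium acetylide 14, made from acetylene 13. The alkyne must be terminal because its CH carbon becomes C3 of ring B, and the silyl group must be bulky so that the ynolate is silylated on oxygen.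

## Roads not taken

**Alternative 1:** The cut is made in ring C only: the C6–methyl bond and the C5–O bond are formed together on an aryne. The chloroarene A2 would be lithiated at C6 between the oxazoline and the chlorine and lose chloride to give the C5–C6 aryne. A methyl carbanion would add at C6 under direction of the oxazoline nitrogen, and the C5 aryllithium would be borylated and oxidised in the same flask to the phenol A1.
- Merits: two bonds in one operation, with regiochemistry set by the directing group and not by the innate preferences of a resorcinol.
- Weak points: it addresses only ring C, the smallest part of the problem, and leaves both depside bonds to be made conventionally. Lithiation at C3 between the two methoxy groups competes with lithiation at C6. The oxazoline must later be forced open to a di-ortho-substituted acid. A1 carries methyl ethers, which cannot be removed in the presence of depside bonds, so they would have to be exchanged for benzyl ethers before coupling.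
- Comparison: for ring C alone this road is probably the more regiosecure and better yielding than the persulfate oxidation of step 12. Against that, the chosen plan reaches acid 24 in three steps from the shared intermediate 2, already in benzyl-protected form.

**Alternative 2:** The cut is made in ring A, between C1 and C6 and between C3 and C4. The enolate of the acetoacetate A4 adds to the crotonate A5, and the adduct closes by Dieckmann condensation to the racemic trans dione A3. Its enol oxygen would be acylated and the ring aromatised late.
- Merits: the cheapest inputs of any route, and a dione with a single enolic oxygen, which avoids the protecting-group sequence of steps 2 to 4. The two stereocentres are erased and need no control.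
- Weak points: the enol ester of a cyclic 1,3-dione is a vinylogous anhydride, so it transfers its acyl group and rearranges from oxygen to carbon. The late dehydrogenation needs a halogen or quinone oxidant in the presence of electron-rich rings and benzyl ethers. The sequence also rebuilds a ring that can be bought as 1.
- Comparison: on cost of materials this road is better. The chosen plan spends four routine steps from 1 to 5 but keeps ring A aromatic and inert throughout.

**Alternative 3:** Ring B is cut at the ester C–O bond and at C1–C6. The diketo-dioxinone A7 on heating gives an acylketene, phenol 5 captures it, and the aryl triketo ester cyclises by aldol condensation of C2 onto the C7 ketone and dehydrates to A6, which is identical with 20.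
- Merits: ring B is built and attached in one flask, with no diazo compound, no photochemistry and no siloxyalkyne, and it arrives at 20 without a desilylation. In step count this road is shorter than the chosen one.
- Weak points: the intermediate is an aryl ester of a β-keto acid, which loses aryloxide readily. The base used for aromatisation threatens that ester. The triketo chain has other ways to close (lactonisation to a pyranone, aldol in the other sense).
- Comparison: the chosen plan accepts more steps. In return, the ring B regiochemistry is fixed by the polarity of ketene and ynol ether and not by competition between condensation modes. The aryl ester is never a β-keto ester, and the two ring B oxygens are differentiated from the moment the ring forms.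

Key step: step 10

Assumption: the enoate double bond of the diazo ketone is used in the E form, since its geometry disappears on aromatisation and only the E form keeps the ester carbonyl away from the ketene; ethynyloxy(triisopropyl)silane is treated as a compound to be made, not bought.

## Steps

Step 1
Reactants: 1 orsellinic acid (2,4-dihydroxy-6-methylbenzoic acid)
Product: 2 benzyl 2,4-dihydroxy-6-methylbenzoate
Conditions: BnBr, KHCO3, DMF, 20 to 40 °C
Reagents that add atoms: benzyl bromide, BrCc1ccccc1
Why: Carboxylate O-alkylation (SN2); KHCO3 deprotonates only the acid, so neither phenol is benzylated, and the mild temperature avoids decarboxylation.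

Step 2
Reactants: 2 benzyl 2,4-dihydroxy-6-methylbenzoate
Product: 3 benzyl 2-hydroxy-6-methyl-4-(prop-2-en-1-yloxy)benzoate
Conditions: allyl bromide (1.05 equiv), K2CO3, acetone, 20 to 56 °C
Reagents that add atoms: allyl bromide, C=CCBr
Why: Williamson ether synthesis; the C4 hydroxyl is the more acidic and unhindered one, while the C2 hydroxyl is held in a hydrogen bond to the ester, so one equivalent of halide should give the 4-allyl ether.

Step 3
Reactants: 3 benzyl 2-hydroxy-6-methyl-4-(prop-2-en-1-yloxy)benzoate
Product: 4 benzyl 2-(benzyloxy)-6-methyl-4-(prop-2-en-1-yloxy)benzoate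
Conditions: BnBr, K2CO3, DMF, 60 °C
Reagents that add atoms: benzyl bromide, BrCc1ccccc1
Why: Williamson ether synthesis under more forcing conditions benzylates the remaining hydrogen-bonded hydroxyl; the allyl ether and the hindered benzyl ester are inert to carbonate.

Step 4
Reactants: 4 benzyl 2-(benzyloxy)-6-methyl-4-(prop-2-en-1-yloxy)benzoate
Product: 5 benzyl 2-(benzyloxy)-4-hydroxy-6-methylbenzoate
Conditions: Pd(PPh3)4 (cat.), morpholine, THF, 20 °C
Reagents that add atoms: none
Why: Tsuji–Trost deallylation; zerovalent palladium ionises the aryl allyl ether to a π-allyl complex that morpholine captures, leaving benzyl ether and benzyl ester untouched.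

Step 5
Reactants: 6 butane-2,3-dione (3 equiv), 7 tert-butyl (triphenylphosphoranylidene)acetate
Product: 8 tert-butyl (2E)-3-methyl-4-oxopent-2-enoate
Conditions: CH2Cl2, 20 °C
Reagents that add atoms: none
Why: Wittig olefination of an activated 1,2-diketone by a stabilised ylide; excess diketone suppresses double olefination, and the stabilised ylide should place the ester trans to the acetyl group (E).

Step 6
Reactants: 8 tert-butyl (2E)-3-methyl-4-oxopent-2-enoate
Product: 9 (2E)-3-methyl-4-oxopent-2-enoic acid
Conditions: CF3CO2H, CH2Cl2, 0 to 20 °C
Reagents that add atoms: none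
Why: Acidolysis of the tert-butyl ester with loss of isobutene; the E keto acid cannot lactonise to a hydroxybutenolide as a Z isomer would.

Step 7
Reactants: 5 benzyl 2-(benzyloxy)-4-hydroxy-6-methylbenzoate, 9 (2E)-3-methyl-4-oxopent-2-enoic acid
Product: 10 benzyl 2-(benzyloxy)-6-methyl-4-{[(2E)-3-methyl-4-oxopent-2-enoyl]oxy}benzoate
Conditions: DCC, DMAP (cat.), CH2Cl2, 0 to 20 °C
Reagents that add atoms: none
Why: Steglich esterification; the only free hydroxyl of 5 attacks the activated acyl group, and the unhindered enoyl carbonyl makes this the easy stage at which to form the A–B depside bond.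

Step 8
Reactants: 10 benzyl 2-(benzyloxy)-6-methyl-4-{[(2E)-3-methyl-4-oxopent-2-enoyl]oxy}benzoate
Product: 12 benzyl 2-(benzyloxy)-4-{[(2E)-5-diazo-3-methyl-4-oxopent-2-enoyl]oxy}-6-methylbenzoate, via trifluoroacetyl diketone 11 (not isolated)
Conditions: LiN(SiMe3)2, THF, −78 °C; CF3CO2CH2CF3; then CH3SO2N3, Et3N, H2O, MeCN, 20 °C
Reagents that add atoms: methanesulfonyl azide, CS(=O)(=O)N=[N+]=[N-]
Why: Detrifluoroacetylative Regitz diazo transfer: kinetic enolisation at the acetyl methyl group, Claisen trifluoroacetylation to 11, then diazo transfer with loss of the trifluoroacetyl group as the acyl sulfonamide. This is the standard route to diazo ketones of enones, where acylation of a diazoalkane fails; the substrate is added to the base so that little free Michael acceptor meets the enolate.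

Step 9
Reactants: 13 acetylene (excess)
Product: 16 ethynyloxy(triisopropyl)silane, via lithium acetylide 14 (not isolated), via lithium ethynolate 15 (not isolated)
Conditions: n-BuLi, THF, −78 °C; t-BuOOLi (from t-BuOOH and LiN(SiMe3)2), −78 to −30 °C; i-Pr3SiOSO2CF3, −78 to 0 °C
Reagents that add atoms: lithium tert-butyl peroxide, [Li+].[O-]OC(C)(C)C; triisopropylsilyl trifluoromethanesulfonate, CC(C)[Si](C(C)C)(C(C)C)OS(=O)(=O)C(F)(F)F
Why: Oxidation of a lithium acetylide to the ynolate by lithium tert-butyl peroxide, then O-silylation by the bulky, hard silyl triflate, is the usual entry to triisopropylsiloxyalkynes. Excess acetylene and low temperature should keep the acetylide monolithiated.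

Step 10
Reactants: 12 benzyl 2-(benzyloxy)-4-{[(2E)-5-diazo-3-methyl-4-oxopent-2-enoyl]oxy}-6-methylbenzoate, 16 ethynyloxy(triisopropyl)silane (2.5 equiv)
Product: 19 benzyl 2-(benzyloxy)-4-({2-hydroxy-6-methyl-4-[(triisopropylsilyl)oxy]benzoyl}oxy)-6-methylbenzoate, via vinylketene 17 (not isolated), via 4-alkenylcyclobutenone 18 (not isolated)
Conditions: hν (350 nm, Pyrex), ClCH2CH2Cl, 20 °C; then 80 °C
Reagents that add atoms: none
Why: Light expels N2 from 12 and the alkenyl group migrates to the carbene centre (photochemical Wolff rearrangement), giving vinylketene 17, whose ketene carbon becomes C2 of ring B. The nucleophilic CH carbon of 16 attacks this carbon and the oxygen-bearing alkyne carbon closes onto the former diazo carbon in a regioselective, asynchronous [2+2] cycloaddition (four-membered ring, bonds C2–C3 and C4–C5), giving the 4-alkenylcyclobutenone 18. At 80 °C, 18 opens reversibly by four-electron conrotatory ring cleavage to a dienylketene, and the isomer with the alkenyl group turned inward closes by thermal six-electron disrotatory electrocyclisation (six-membered ring B, bond C1–C2) to a cyclohexadienone that enolises to phenol 19. The closest known reaction is the second-generation Danheiser benzannulation of α,β-unsaturated diazo ketones with siloxyalkynes, which gives resorcinol monosilyl ethers of this kind. No stereocentre remains: the C4 centre of racemic 18 and the alkene geometry are both erased on aromatisation. The regiochemistry needed (siloxy group at C4, meta to the new hydroxyl) is secured by the polarisation of the partners: an electrophilic ketene carbon and an alkyne whose positive charge is stabilised at the oxygen-bearing carbon. The chemoselectivity needed (cycloaddition, not capture of the ketene) is secured by the E geometry, which keeps the ester carbonyl from the ketene carbon, by the benzyl ether on ring A, which leaves no free hydroxyl, and by the hydrogen bond that ties up the new C2 hydroxyl. Irradiation at 350 nm should excite the diazo ketone but not the aryl esters.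

Step 11
Reactants: 19 benzyl 2-(benzyloxy)-4-({2-hydroxy-6-methyl-4-[(triisopropylsilyl)oxy]benzoyl}oxy)-6-methylbenzoate
Product: 20 benzyl 2-(benzyloxy)-4-[(2,4-dihydroxy-6-methylbenzoyl)oxy]-6-methylbenzoate
Conditions: Bu4NF, AcOH, THF, 0 °C
Reagents that add atoms: none
Why: Fluoride-induced cleavage of the aryl silyl ether; acetic acid buffers the phenoxide so that the aryl ester bonds are not transesterified.

Step 12
Reactants: 2 benzyl 2,4-dihydroxy-6-methylbenzoate
Product: 22 benzyl 2,4,5-trihydroxy-6-methylbenzoate, via aryl potassium sulfate 21 (not isolated)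
Conditions: K2S2O8, aq. KOH, pyridine, 0 to 20 °C; then aq. HCl, 80 °C, argon
Reagents that add atoms: potassium peroxodisulfate, [K+].[K+].[O-]S(=O)(=O)OOS(=O)(=O)[O-]
Why: Elbs persulfate oxidation; the phenoxide attacks peroxodisulfate through the carbon para to the C2 oxygen, and C5 is the only open para position. The aryl sulfate 21 is then hydrolysed in acid, which the hindered benzyl ester should survive.

Step 13
Reactants: 22 benzyl 2,4,5-trihydroxy-6-methylbenzoate
Product: 23 benzyl 2,4,5-tris(benzyloxy)-6-methylbenzoate
Conditions: BnBr (3.6 equiv), K2CO3, DMF, 60 °C, argon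
Reagents that add atoms: benzyl bromide, BrCc1ccccc1
Why: Williamson ether synthesis on all three phenols, carried out at once and under argon because 22 is air-sensitive.

Step 14
Reactants: 23 benzyl 2,4,5-tris(benzyloxy)-6-methylbenzoate
Product: 24 2,4,5-tris(benzyloxy)-6-methylbenzoic acid
Conditions: KOH, DMSO–H2O, 90 °C; then aq. HCl
Reagents that add atoms: potassium hydroxide, [K+].[OH-]
Why: Saponification of a di-ortho-substituted benzoate needs hydroxide in aqueous DMSO; attack at the carbonyl or at the benzylic carbon both give the acid, and the aryl benzyl ethers are stable to base.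

Step 15
Reactants: 24 2,4,5-tris(benzyloxy)-6-methylbenzoic acid, 20 benzyl 2-(benzyloxy)-4-[(2,4-dihydroxy-6-methylbenzoyl)oxy]-6-methylbenzoate
Product: 26 benzyl 2-(benzyloxy)-4-[(2-hydroxy-6-methyl-4-{[2,4,5-tris(benzyloxy)-6-methylbenzoyl]oxy}benzoyl)oxy]-6-methylbenzoate, via mixed trifluoroacetic anhydride 25 (not isolated)
Conditions: (CF3CO)2O, toluene, 20 °C; then 20
Reagents that add atoms: none
Why: Depside esterification through the mixed trifluoroacetic anhydride, the classical method for 2,6-disubstituted benzoic acids, which acylate through an acylium-like species. Only the C4 hydroxyl of ring B should react, because the C2 hydroxyl is hydrogen-bonded to the adjacent ester.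

Step 16
Reactants: 26 benzyl 2-(benzyloxy)-4-[(2-hydroxy-6-methyl-4-{[2,4,5-tris(benzyloxy)-6-methylbenzoyl]oxy}benzoyl)oxy]-6-methylbenzoate
Product: 27 2-hydroxy-4-({2-hydroxy-6-methyl-4-[(2,4,5-trihydroxy-6-methylbenzoyl)oxy]benzoyl}oxy)-6-methylbenzoic acid (CNP0248995.0)
Conditions: H2 (1 atm), 10% Pd/C, EtOAc–THF, 20 °C; work-up under argon
Reagents that add atoms: none
Why: Hydrogenolysis of one benzyl ester and four benzyl ethers; the neutral conditions spare both aryl ester bonds, and the product is handled under argon because ring C is oxidisable.

## Compound list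

1 | orsellinic acid (2,4-dihydroxy-6-methylbenzoic acid) | Cc1cc(O)cc(O)c1C(=O)O | starting material
2 | benzyl 2,4-dihydroxy-6-methylbenzoate | Cc1cc(O)cc(O)c1C(=O)OCc1ccccc1 | intermediate
3 | benzyl 2-hydroxy-6-methyl-4-(prop-2-en-1-yloxy)benzoate | Cc1cc(OCC=C)cc(O)c1C(=O)OCc1ccccc1 | intermediate
4 | benzyl 2-(benzyloxy)-6-methyl-4-(prop-2-en-1-yloxy)benzoate | Cc1cc(OCC=C)cc(OCc2ccccc2)c1C(=O)OCc1ccccc1 | intermediate
5 | benzyl 2-(benzyloxy)-4-hydroxy-6-methylbenzoate | Cc1cc(O)cc(OCc2ccccc2)c1C(=O)OCc1ccccc1 | intermediate
6 | butane-2,3-dione | CC(=O)C(C)=O | starting material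
7 | tert-butyl (triphenylphosphoranylidene)acetate | CC(C)(C)OC(=O)C=P(c1ccccc1)(c1ccccc1)c1ccccc1 | starting material
8 | tert-butyl (2E)-3-methyl-4-oxopent-2-enoate | CC(=O)/C(C)=C/C(=O)OC(C)(C)C | intermediate
9 | (2E)-3-methyl-4-oxopent-2-enoic acid | CC(=O)/C(C)=C/C(=O)O | intermediate
10 | benzyl 2-(benzyloxy)-6-methyl-4-{[(2E)-3-methyl-4-oxopent-2-enoyl]oxy}benzoate | CC(=O)/C(C)=C/C(=O)Oc1cc(C)c(C(=O)OCc2ccccc2)c(OCc2ccccc2)c1 | intermediate
11 | benzyl 2-(benzyloxy)-6-methyl-4-{[(2E)-7,7,7-trifluoro-3-methyl-4,6-dioxohept-2-enoyl]oxy}benzoate (not isolated) | FC(F)(F)C(=O)CC(=O)/C(C)=C/C(=O)Oc1cc(C)c(C(=O)OCc2ccccc2)c(OCc2ccccc2)c1 | intermediate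
12 | benzyl 2-(benzyloxy)-4-{[(2E)-5-diazo-3-methyl-4-oxopent-2-enoyl]oxy}-6-methylbenzoate | [N-]=[N+]=CC(=O)/C(C)=C/C(=O)Oc1cc(C)c(C(=O)OCc2ccccc2)c(OCc2ccccc2)c1 | intermediate
13 | acetylene (ethyne) | C#C | starting material
14 | lithium acetylide (not isolated) | [Li+].[C-]#C | intermediate
15 | lithium ethynolate (not isolated) | [Li+].[O-]C#C | intermediate
16 | ethynyloxy(triisopropyl)silane | C#CO[Si](C(C)C)(C(C)C)C(C)C | intermediate
17 | benzyl 2-(benzyloxy)-6-methyl-4-{[(2E)-3-methyl-5-oxopenta-2,4-dienoyl]oxy}benzoate (vinylketene, not isolated) | O=C=C/C(C)=C/C(=O)Oc1cc(C)c(C(=O)OCc2ccccc2)c(OCc2ccccc2)c1 | intermediate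
18 | benzyl 2-(benzyloxy)-6-methyl-4-({(2E)-3-[4-oxo-2-(triisopropylsilyloxy)cyclobut-2-en-1-yl]but-2-enoyl}oxy)benzoate (racemic, not isolated) | O=C1C=C(O[Si](C(C)C)(C(C)C)C(C)C)C1/C(C)=C/C(=O)Oc1cc(C)c(C(=O)OCc2ccccc2)c(OCc2ccccc2)c1 | intermediate
19 | benzyl 2-(benzyloxy)-4-({2-hydroxy-6-methyl-4-[(triisopropylsilyl)oxy]benzoyl}oxy)-6-methylbenzoate | Cc1cc(O[Si](C(C)C)(C(C)C)C(C)C)cc(O)c1C(=O)Oc1cc(C)c(C(=O)OCc2ccccc2)c(OCc2ccccc2)c1 | intermediate
20 | benzyl 2-(benzyloxy)-4-[(2,4-dihydroxy-6-methylbenzoyl)oxy]-6-methylbenzoate | Cc1cc(O)cc(O)c1C(=O)Oc1cc(C)c(C(=O)OCc2ccccc2)c(OCc2ccccc2)c1 | intermediate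
21 | benzyl 2,4-dihydroxy-6-methyl-5-(sulfonatooxy)benzoate, potassium salt (not isolated) | Cc1c(OS(=O)(=O)[O-])c(O)cc(O)c1C(=O)OCc1ccccc1.[K+] | intermediate
22 | benzyl 2,4,5-trihydroxy-6-methylbenzoate | Cc1c(O)c(O)cc(O)c1C(=O)OCc1ccccc1 | intermediate
23 | benzyl 2,4,5-tris(benzyloxy)-6-methylbenzoate | Cc1c(OCc2ccccc2)c(OCc2ccccc2)cc(OCc2ccccc2)c1C(=O)OCc1ccccc1 | intermediate
24 | 2,4,5-tris(benzyloxy)-6-methylbenzoic acid | Cc1c(OCc2ccccc2)c(OCc2ccccc2)cc(OCc2ccccc2)c1C(=O)O | intermediate
25 | 2,4,5-tris(benzyloxy)-6-methylbenzoic trifluoroacetic anhydride (not isolated) | Cc1c(OCc2ccccc2)c(OCc2ccccc2)cc(OCc2ccccc2)c1C(=O)OC(=O)C(F)(F)F | intermediate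
26 | benzyl 2-(benzyloxy)-4-[(2-hydroxy-6-methyl-4-{[2,4,5-tris(benzyloxy)-6-methylbenzoyl]oxy}benzoyl)oxy]-6-methylbenzoate | Cc1c(OCc2ccccc2)c(OCc2ccccc2)cc(OCc2ccccc2)c1C(=O)Oc1cc(C)c(C(=O)Oc2cc(C)c(C(=O)OCc3ccccc3)c(OCc3ccccc3)c2)c(O)c1 | intermediate
27 | 2-hydroxy-4-({2-hydroxy-6-methyl-4-[(2,4,5-trihydroxy-6-methylbenzoyl)oxy]benzoyl}oxy)-6-methylbenzoic acid | Cc1cc(OC(=O)c2c(C)cc(OC(=O)c3c(O)cc(O)c(O)c3C)cc2O)cc(O)c1C(=O)O | target

## Step count and least certain steps

Total step count: 16. Longest linear sequence: 10 steps (steps 1, 2, 3, 4, 7, 8, 10, 11, 15, 16).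

**Step 10 (key step).** The most likely failure is loss of the vinylketene to paths other than the [2+2] cycloaddition. The enoate double bond can photoisomerise, which would let the ester carbonyl close onto the ketene. The aryl ester can undergo photo-Fries migration if it absorbs. The cyclobutenone can convert incompletely if outward rotation of the alkenyl group dominates on ring opening.
Fallback: an acyl-transfer route that forms the A–B ester from an intact ring B. Orsellinic acid 1 would be condensed with acetone and trifluoroacetic anhydride to 7-hydroxy-2,2,5-trimethyl-4H-1,3-benzodioxin-4-one F1 and silylated to 2,2,5-trimethyl-7-[(triisopropylsilyl)oxy]-4H-1,3-benzodioxin-4-one F2. F2 would then be irradiated in the presence of phenol 5, which traps the o-quinone ketene released with loss of acetone. This sets out from 1 and 5 and returns to the route at 19.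

**Step 9.** The unsubstituted case is the least documented member of the class. Lithium acetylide can disproportionate before oxygen transfer, the unhindered ynolate can be silylated on carbon instead of oxygen, and the volatile product can be lost on isolation.
Fallback: a route without an ynolate. Commercial dichloroacetaldehyde would be silylated on oxygen (i-Pr3SiOSO2CF3, Et3N) to [(2,2-dichloroethenyl)oxy](triisopropyl)silane F3. Two equivalents of n-BuLi would then cause deprotonation, loss of chloride and chlorine–lithium exchange to lithium [(triisopropylsilyl)oxy]acetylide F4, as in the dichlorovinyl ether route to alkyl ethynyl ethers, and protonation gives 16. This replaces 13 as the starting point and returns at 16.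

**Step 8.** The lithium enolate of 10 may add in conjugate fashion to the ene-dicarbonyl unit of a second molecule or attack the aryl ester, and deprotonation at the C3 methyl group may compete.
Fallback: acylation of a diazoalkane with no enolate involved. Glyoxylic acid and tert-butyl 2-(triphenylphosphoranylidene)propanoate would give (2E)-4-tert-butoxy-3-methyl-4-oxobut-2-enoic acid F5 by Wittig reaction. Steglich esterification of F5 with 5 would give the mixed diester 4-{3-(benzyloxy)-4-[(benzyloxy)carbonyl]-5-methylphenyl} 1-tert-butyl (2E)-2-methylbut-2-enedioate F6. Acidolysis would give (2E)-4-{3-(benzyloxy)-4-[(benzyloxy)carbonyl]-5-methylphenoxy}-2-methyl-4-oxobut-2-enoic acid F7. Oxalyl chloride would give benzyl 2-(benzyloxy)-4-{[(2E)-4-chloro-3-methyl-4-oxobut-2-enoyl]oxy}-6-methylbenzoate F8, and (trimethylsilyl)diazomethane at 0 °C would convert F8 into 12. Dipolar addition to the double bond is the known weakness of this fallback, which is why it is not the first choice. It sets out from 5 and returns at 12.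

**Step 12.** Persulfate oxidations often stop at partial conversion and can over-oxidise the electron-rich product, and the triol is air-sensitive.
Fallback: oxidation to the quinone level and reduction back. Compound 2 would be oxidised with ON(SO3K)2 (Teuber oxidation, para to the C2 oxygen) to benzyl 4-hydroxy-2-methyl-3,6-dioxocyclohexa-1,4-diene-1-carboxylate F9, and F9 reduced with Na2S2O4 to 22. This sets out from 2 and returns at 22.

**Step 11.** Free phenoxide generated on desilylation may attack an aryl ester bond, causing acyl migration or cleavage of the didepside.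
Fallback: acylation of the silyl ether without freeing the phenol. Acid 24 would be converted with cyanuric fluoride into 2,4,5-tris(benzyloxy)-6-methylbenzoyl fluoride F10, and 19 treated with F10 and catalytic Bu4N[Ph3SiF2], so that fluoride-catalysed acyl transfer to the silyl ether gives 26 directly. This sets out from 19 and 24 and returns at 26, bypassing 20 and 25.

## Further compounds

F1 | step 10 | 7-hydroxy-2,2,5-trimethyl-4H-1,3-benzodioxin-4-one | Cc1cc(O)cc2OC(C)(C)OC(=O)c12
F2 | step 10 | 2,2,5-trimethyl-7-[(triisopropylsilyl)oxy]-4H-1,3-benzodioxin-4-one | Cc1cc(O[Si](C(C)C)(C(C)C)C(C)C)cc2OC(C)(C)OC(=O)c12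
F3 | step 9 | [(2,2-dichloroethenyl)oxy](triisopropyl)silane | ClC(Cl)=CO[Si](C(C)C)(C(C)C)C(C)C
F4 | step 9 | lithium [(triisopropylsilyl)oxy]acetylide | [Li+].[C-]#CO[Si](C(C)C)(C(C)C)C(C)C
F5 | step 8 | (2E)-4-tert-butoxy-3-methyl-4-oxobut-2-enoic acid | CC(C)(C)OC(=O)/C(C)=C/C(=O)O
F6 | step 8 | 4-{3-(benzyloxy)-4-[(benzyloxy)carbonyl]-5-methylphenyl} 1-tert-butyl (2E)-2-methylbut-2-enedioate | CC(C)(C)OC(=O)/C(C)=C/C(=O)Oc1cc(C)c(C(=O)OCc2ccccc2)c(OCc2ccccc2)c1
F7 | step 8 | (2E)-4-{3-(benzyloxy)-4-[(benzyloxy)carbonyl]-5-methylphenoxy}-2-methyl-4-oxobut-2-enoic acid | OC(=O)/C(C)=C/C(=O)Oc1cc(C)c(C(=O)OCc2ccccc2)c(OCc2ccccc2)c1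
F8 | step 8 | benzyl 2-(benzyloxy)-4-{[(2E)-4-chloro-3-methyl-4-oxobut-2-enoyl]oxy}-6-methylbenzoate | ClC(=O)/C(C)=C/C(=O)Oc1cc(C)c(C(=O)OCc2ccccc2)c(OCc2ccccc2)c1
F9 | step 12 | benzyl 4-hydroxy-2-methyl-3,6-dioxocyclohexa-1,4-diene-1-carboxylate | CC1=C(C(=O)OCc2ccccc2)C(=O)C=C(O)C1=O
F10 | step 11 | 2,4,5-tris(benzyloxy)-6-methylbenzoyl fluoride | Cc1c(OCc2ccccc2)c(OCc2ccccc2)cc(OCc2ccccc2)c1C(F)=O
A1 | alternative 1 | 2-(3-hydroxy-4,6-dimethoxy-2-methylphenyl)-4,4-dimethyl-4,5-dihydro-1,3-oxazole | COc1cc(OC)c(C2=NC(C)(C)CO2)c(C)c1O
A2 | alternative 1 | 2-(5-chloro-2,4-dimethoxyphenyl)-4,4-dimethyl-4,5-dihydro-1,3-oxazole | COc1cc(OC)c(C2=NC(C)(C)CO2)cc1Cl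
A3 | alternative 2 | benzyl (1S,6R)-6-methyl-2,4-dioxocyclohexane-1-carboxylate (racemic, trans) | C[C@@H]1CC(=O)CC(=O)[C@H]1C(=O)OCc1ccccc1
A4 | alternative 2 | benzyl 3-oxobutanoate | CC(=O)CC(=O)OCc1ccccc1
A5 | alternative 2 | ethyl (2E)-but-2-enoate | C/C=C/C(=O)OCC
A6 | alternative 3 | benzyl 2-(benzyloxy)-4-[(2,4-dihydroxy-6-methylbenzoyl)oxy]-6-methylbenzoate (identical with 20) | Cc1cc(OC(=O)c2c(C)cc(O)cc2O)cc(OCc2ccccc2)c1C(=O)OCc1ccccc1
A7 | alternative 3 | 6-(2,4-dioxopentyl)-2,2-dimethyl-4H-1,3-dioxin-4-one | CC(=O)CC(=O)CC1=CC(=O)OC(C)(C)O1
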